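**Plan**

- Target: 2-nonadecylcyclohexa-2,5-diene-1,4-dione, ring numbered C1(=O), C2(nonadecyl), C3H, C4(=O), C5H, C6H; it is achiral.
- Retrosynthesis: C4=O and C1=O go back to C4–OMe and C1–OH, and C1–O goes back to C1–acetyl. The ring bonds C1–C2 and C5–C6 are then cut together, giving 4-methoxy-6-nonadecyl-2-pyrone and but-3-yn-2-one. The last cut is the bond between the first and second chain carbons (pyrone 6-methyl plus a C18 iodide).
- Enabling feature: ring atoms C2–C3–C4–C5, with oxygen on C4, are the C6–C5–C4–C3 diene of a 4-alkoxy-2-pyrone (a triketide-type lactone, in keeping with the polyketide origin of alkylquinones). C6–C1 is a terminal alkyne whose acyl group marks the later C1 oxygen, and the 1,4-oxygen pattern is the "para" orientation of a 2-donor diene with an acceptor alkyne.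
- Forward: the chain is joined first by lateral alkylation. The only ring is then built in one pyrone–alkyne Diels–Alder/CO2 extrusion. Acetyl is converted to acetoxy, then hydroxy, and the methoxyphenol is oxidised to the quinone.
- Stereochemistry: none in the target. The two bridgehead centres of the transient cycloadduct are racemic and vanish on aromatisation.

Key step: step 2

**Route**

Step 1
Reactants: 1 4-methoxy-6-methyl-2H-pyran-2-one; 2 1-iodooctadecane
Product: 4 4-methoxy-6-nonadecyl-2H-pyran-2-one, via lithium dienolate 3 (not isolated)
Conditions: LiN(iPr)2 (1.1 equiv), THF, −78 °C; then 2, DMPU, −78 → −20 °C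
Reagents that add atoms: none
Why: Lateral (vinylogous) deprotonation of the 6-methyl group gives the extended lithium dienolate 3, which should be C-alkylated at its exocyclic carbon by the primary iodide in an SN2 enolate alkylation.

Step 2
Reactants: 4 4-methoxy-6-nonadecyl-2H-pyran-2-one; 5 but-3-yn-2-one
Product: 7 1-(4-methoxy-2-nonadecylphenyl)ethan-1-one, via bridged lactone adduct 6 (not isolated)
Conditions: 5 (6 equiv), BHT (cat.), toluene, 150 °C, sealed tube
Reagents that add atoms: none
Why: The electron-rich diene C3=C4–C5=C6 of pyrone 4 should add to the acetylenic ketone 5 in a concerted, normal-electron-demand [4+2] cycloaddition to give the bridged lactone 6, which at the same temperature loses CO2 by retro-[4+2] cycloreversion and so delivers the benzene ring directly at the arene oxidation level. The closest known reaction type is the 2-pyrone–alkyne Diels–Alder/decarboxylation benzannulation, as known for 4-methoxy-6-methyl-2-pyrone with propiolates and acetylenedicarboxylates. The only ring that persists, the six-membered carbocycle, is closed by intermolecular suprafacial cycloaddition (pyrone C3 to the terminal alkyne carbon and pyrone C6 to the acetyl-bearing alkyne carbon, which become the quinone bonds C5–C6 and C1–C2), while the lactone bridge is a temporary ring that leaves as CO2. The two bridgehead stereocentres of 6 arise as a racemate and are both erased on aromatisation, so no stereocontrol is needed. The step needs regioselectivity, and the substrate should secure it because the 4-methoxy group and the ring oxygen on C6 both place the largest HOMO coefficient on pyrone C3, which pairs with the unsubstituted β-carbon of the ynone (largest LUMO coefficient), so that the acetyl group comes to stand next to the nonadecyl-bearing carbon and para to the methoxy group. An excess of the volatile ynone and a radical inhibitor keep the dienophile available during the slow addition at the fully substituted C6 terminus.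

Step 3
Reactants: 7 1-(4-methoxy-2-nonadecylphenyl)ethan-1-one
Product: 8 4-methoxy-2-nonadecylphenyl acetate
Conditions: mCPBA (1.5 equiv), CF3CO2H (cat.), CH2Cl2, 0 °C → rt
Reagents that add atoms: mCPBA (3-chloroperoxybenzoic acid), OOC(=O)c1cccc(Cl)c1
Why: Baeyer–Villiger oxidation, in which the aryl group, made electron-rich by the para-methoxy group, should migrate in preference to methyl in the Criegee adduct and so place oxygen on ring carbon C1.

Step 4
Reactants: 8 4-methoxy-2-nonadecylphenyl acetate
Product: 9 4-methoxy-2-nonadecylphenol
Conditions: K2CO3 (0.2 equiv), MeOH–THF, rt, under N2; then aq. NH4Cl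
Reagents that add atoms: none
Why: Base-catalysed transesterification (methanolysis) of the reactive aryl ester should free the phenol and leave the aryl methyl ether and the chain untouched.

Step 5
Reactants: 9 4-methoxy-2-nonadecylphenol
Product: 10 2-nonadecylcyclohexa-2,5-diene-1,4-dione
Conditions: PhI(OAc)2 (1.1 equiv), MeCN–THF–H2O, 0 °C
Reagents that add atoms: water, O
Why: Oxidative dearomatisation of a para-methoxyphenol, in which ligand exchange at iodine and two-electron oxidation give the phenoxonium ion, water adds at the methoxy-bearing para carbon, and the hemiketal collapses with loss of methanol to the para-quinone.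

**Compound list**

1 | 4-methoxy-6-methyl-2H-pyran-2-one | COC1=CC(=O)OC(C)=C1 | starting material
2 | 1-iodooctadecane | CCCCCCCCCCCCCCCCCCI | starting material
3 | lithium 4-methoxy-6-methylidene-6H-pyran-2-olate (extended dienolate of 1, not isolated) | C=C1C=C(OC)C=C(O[Li])O1 | intermediate
4 | 4-methoxy-6-nonadecyl-2H-pyran-2-one | CCCCCCCCCCCCCCCCCCCC1=CC(OC)=CC(=O)O1 | intermediate
5 | but-3-yn-2-one | CC(=O)C#C | starting material
6 | 7-acetyl-5-methoxy-1-nonadecyl-2-oxabicyclo[2.2.2]octa-5,7-dien-3-one (racemic, relative configuration fixed by the bicycle, not isolated) | CCCCCCCCCCCCCCCCCCCC12OC(=O)C(C=C1C(C)=O)C(OC)=C2 | intermediate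
7 | 1-(4-methoxy-2-nonadecylphenyl)ethan-1-one | CCCCCCCCCCCCCCCCCCCC1=CC(OC)=CC=C1C(C)=O | intermediate
8 | 4-methoxy-2-nonadecylphenyl acetate | CCCCCCCCCCCCCCCCCCCC1=CC(OC)=CC=C1OC(C)=O | intermediate
9 | 4-methoxy-2-nonadecylphenol | CCCCCCCCCCCCCCCCCCCC1=CC(OC)=CC=C1O | intermediate
10 | 2-nonadecylcyclohexa-2,5-diene-1,4-dione (2-nonadecyl-1,4-benzoquinone) | CCCCCCCCCCCCCCCCCCCC1=CC(=O)C=CC1=O | target

**Step count and risks**

Total steps: 5. Longest linear sequence: 5 steps (1 → 4 → 7 → 8 → 9 → 10).

Steps most likely to fail:

1. Step 2. Thermal polymerisation of the ynone may outrun the slow cycloaddition at the fully substituted C6 terminus, and regiocontrol may erode at the high temperature. The fallback sets out from pyrone 4 and comes back at phenol 9. Pyrone 4 is heated with commercial 2-ethynyl-4,4,5,5-tetramethyl-1,3,2-dioxaborolane (mesitylene, 170–180 °C, sealed vessel). The same cycloaddition/CO2 extrusion should give the arylboronate 2-(4-methoxy-2-nonadecylphenyl)-4,4,5,5-tetramethyl-1,3,2-dioxaborolane F1, with boron where the acetyl group stood. Oxidation of the C–B bond (H2O2, NaOH, THF, 0 °C) should then give phenol 9, so steps 3 and 4 are not needed. The alkynylboronate is thermally robust, but its weaker polarisation leaves regiocontrol to the diene alone, so a regioisomeric boronate, if formed, would be removed by chromatography at the stage of F1.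

2. Step 1. Deprotonation at ring carbon C3 and self-condensation of the lithiated pyrone may compete, and alkylation by the poorly soluble long-chain iodide may be slow at low temperature. The fallback sets out from iodide 2 and comes back at pyrone 4. Iodide 2 is used to alkylate the dilithium dianion of commercial 4-hydroxy-6-methyl-2H-pyran-2-one (2.2 equiv LiN(iPr)2, THF–DMPU, −78 → 0 °C). In this dianion C3 is masked inside the first enolate and the second, more reactive charge sits on the 6-methyl carbon. This should give 4-hydroxy-6-nonadecyl-2H-pyran-2-one F2, and O-methylation (Me2SO4, K2CO3, acetone, reflux) should return pyrone 4.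

3. Step 3. Electrophilic oxidation of the electron-rich ring by the peracid may compete, and Criegee adduct formation may be slow at the ortho-hindered, twisted carbonyl. The fallback sets out from ketone 7 and comes back at phenol 9. Ketone 7 is treated with MeMgBr (THF, 0 °C) to give the tertiary benzylic alcohol 2-(4-methoxy-2-nonadecylphenyl)propan-2-ol F3. H2O2 with BF3·OEt2 (CH2Cl2, 0 °C) should convert it into the benzylic hydroperoxide, which rearranges with aryl migration (Hock-type hydroperoxide rearrangement) and hydrolyses to phenol 9 and acetone, bypassing the peracid and acetate 8.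

Further compounds
F1 | step 2 | 2-(4-methoxy-2-nonadecylphenyl)-4,4,5,5-tetramethyl-1,3,2-dioxaborolane | CCCCCCCCCCCCCCCCCCCC1=CC(OC)=CC=C1B2OC(C)(C)C(C)(C)O2
F2 | step 1 | 4-hydroxy-6-nonadecyl-2H-pyran-2-one | CCCCCCCCCCCCCCCCCCCC1=CC(O)=CC(=O)O1
F3 | step 3 | 2-(4-methoxy-2-nonadecylphenyl)propan-2-ol | CCCCCCCCCCCCCCCCCCCC1=CC(OC)=CC=C1C(C)(C)O
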